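**Retrosynthetic overview**
- Odoratisol A (5) is the 8–5′ heterodimer of two propenylphenols. Disconnect O1–C2 (phenol oxygen onto a p-quinone methide) and C3–C3a (C8 of the syringyl unit to C5 of the guaiacyl unit).
- Both bonds form in one oxidative operation from (E)-isoeugenol (1) and (E)-4-propenylsyringol (2): radical C–C coupling gives dienone 3, which tautomerises to phenol quinone methide 4 and then closes.
- The dihydrofuran ring is the only ring made; C3–C3a forms first and O1–C2 last. Both arene rings are bought.
- C3 is set in the C–C coupling by a chiral oxovanadium Schiff-base catalyst with O2 as terminal oxidant; C2 follows as trans in the ring closure.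

Assumption: 1 and 2 are bought as the E isomers, and the route is written for the enantiomer of the tert-leucine-derived ligand that gives the (2S,3S) series; the first run shows which one that is.

**Step 1**
Reactants: 1 (E)-isoeugenol, 2-methoxy-4-[(E)-prop-1-enyl]phenol (3 equiv); 2 (E)-4-propenylsyringol, 2,6-dimethoxy-4-[(E)-prop-1-enyl]phenol (1 equiv, added slowly)
Product: 5 odoratisol A, via dienone quinone methide 3 (not isolated), via phenol quinone methide 4 (not isolated)
Conditions: VO(OiPr)3 (10 mol %), 2-[(3,5-di-tert-butyl-2-hydroxybenzylidene)amino]-3,3-dimethylbutanoic acid (12 mol %, the enantiomer that delivers (2S,3S)-5), O2 (1 atm), AcOH (2 equiv), PhCl, 0 °C to rt, 2 added over 8 h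
Reagents that add atoms: none
Why: Proposed new method: an enantioselective variant of the oxidative 8–5′ coupling of propenylphenols, in which pentavalent vanadium oxidises the more electron-rich phenol 2 by inner-sphere electron transfer to its persistent quinone methide radical (both ortho positions carry OMe, so it can bond only through C8 or O), this radical attacks C5 of isoeugenol held as the vanadium phenolate (C5 lies next to the metal-bound oxygen, inside the pocket walled by the tert-butyl groups of the ligand, so one face of the incoming C8 terminus is selected and the later C3 is fixed as S), the adduct passes its electron to vanadium (tetravalent vanadium is returned to the pentavalent state by O2) to give dienone 3, which tautomerises to phenol 4, whose phenol oxygen adds to the p-quinone methide (intramolecular oxa-Michael, 5-exo) anti to the methyl group to set C2 as S in the trans ring, the isomer that acid also favours by reversible reopening to 4; the closest known reactions are the racemic Ag2O- or peroxidase-mediated dimerisation of isoeugenol to the trans-dihydrobenzofuran dehydrodiisoeugenol, the vanadium Schiff-base/O2 oxidative coupling of alkenyl phenols, and the enantioselective vanadium-catalysed oxidative coupling of phenols and 2-naphthols.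

**Compound list**
1 | (E)-isoeugenol, 2-methoxy-4-[(E)-prop-1-en-1-yl]phenol | C/C=C/c1ccc(O)c(OC)c1 | starting material
2 | (E)-4-propenylsyringol, 2,6-dimethoxy-4-[(E)-prop-1-en-1-yl]phenol | C/C=C/c1cc(OC)c(O)c(OC)c1 | starting material
3 | dienone quinone methide, 6-[(2R)-1-(3,5-dimethoxy-4-oxocyclohexa-2,5-dien-1-ylidene)propan-2-yl]-2-methoxy-4-[(E)-prop-1-en-1-yl]cyclohexa-2,4-dien-1-one (ring carbon C6 not assigned; this centre is erased on tautomerisation) | C/C=C/C1=CC([C@H](C)C=C2C=C(OC)C(=O)C(OC)=C2)C(=O)C(OC)=C1 | intermediate
4 | phenol quinone methide, 4-[(2R)-2-{2-hydroxy-3-methoxy-5-[(E)-prop-1-en-1-yl]phenyl}propylidene]-2,6-dimethoxycyclohexa-2,5-dien-1-one (same spatial arrangement as C3 of 5; the descriptor changes only because the priorities change) | C/C=C/c1cc(OC)c(O)c(c1)[C@H](C)C=C1C=C(OC)C(=O)C(OC)=C1 | intermediate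
5 | odoratisol A, 4-[(2S,3S)-7-methoxy-3-methyl-5-[(E)-prop-1-en-1-yl]-2,3-dihydro-1-benzofuran-2-yl]-2,6-dimethoxyphenol (2,3-trans) | C/C=C/c1cc(OC)c2c(c1)[C@H](C)[C@@H](c1cc(OC)c(O)c(OC)c1)O2 | target

**Totals**
Total step count: 1. Longest linear sequence: 1 step.

**Steps most likely to fail**
The route has a single step, so the ranking has one entry.

Step 1 carries three risks:
- **Chemoselectivity.** Dehydrodiisoeugenol from 1 alone, and 8–8′ and 8–O–4′ dimers of 2, compete with the cross-coupling. Excess 1 and slow addition of 2 keep the radical of 2 scarce, and 5 is separated from dehydrodiisoeugenol and recovered 1 on silica. A realistic expectation is 20–30 % based on 2.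
- **Over-oxidation.** Product 5 is itself a syringyl phenol and can be oxidised further, so the run is stopped at partial conversion of 2.
- **Enantioinduction.** The level and the sense of induction are unproven. They are read from a first small run by chiral HPLC and optical rotation, and a partial ee is completed by recrystallisation.

Fallback, setting out again from 1 and 2: control by the catalyst is given up and replaced by resolution. 1 (3 equiv) and 2 are coupled with Ag2O (1.2 equiv on 2, toluene/acetone 2:1, rt, dark), the classical racemic coupling of propenylphenols. It runs through the racemic dienone quinone methide F1 and the racemic phenol quinone methide F2, neither isolated, to racemic trans-odoratisol A F3. F3 is freed from dehydrodiisoeugenol on silica and resolved by preparative chromatography on an amylose tris(3,5-dimethylphenylcarbamate) phase, the type of phase that separates the enantiomers of dehydrodiisoeugenol. The (2S,3S) enantiomer, identified by its CD spectrum and rotation against the natural product, is 5, where the fallback rejoins the route; the other enantiomer is set aside.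

**Further compounds**
F1 | step 1 | racemic dienone quinone methide (3 and its enantiomer, 1:1) | C/C=C/C1=CC([C@H](C)C=C2C=C(OC)C(=O)C(OC)=C2)C(=O)C(OC)=C1.C/C=C/C1=CC([C@@H](C)C=C2C=C(OC)C(=O)C(OC)=C2)C(=O)C(OC)=C1
F2 | step 1 | racemic phenol quinone methide (4 and its enantiomer, 1:1) | C/C=C/c1cc(OC)c(O)c(c1)[C@H](C)C=C1C=C(OC)C(=O)C(OC)=C1.C/C=C/c1cc(OC)c(O)c(c1)[C@@H](C)C=C1C=C(OC)C(=O)C(OC)=C1
F3 | step 1 | racemic trans-odoratisol A (5 and its (2R,3R) enantiomer, 1:1) | C/C=C/c1cc(OC)c2c(c1)[C@H](C)[C@@H](c1cc(OC)c(O)c(OC)c1)O2.C/C=C/c1cc(OC)c2c(c1)[C@@H](C)[C@H](c1cc(OC)c(O)c(OC)c1)O2
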